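**Strategy**

Everything rests on disconnecting ring C of unit B (the epiafzelechin unit) at its C4–C4a bond. The precursor is a chiral aryl propargyl ether: O1–C2 is already in place, C3≡C4 is an alkyne, C4 carries C8 of the epicatechin-(4β→6)-epicatechin half, and the phloroglucinol ring carries unit A para to O1. A gold-catalysed 6-endo-dig hydroarylation closes the last ring and joins C4 to C4a in one operation. It exploits two features: unit A at C6 lies para to O1, so both ortho carbons are equivalent and only the 4→6 isomer can arise; and the all-cis C2/C3/C4 triad can be read off from C2 alone through the C3=C4 bond.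

Key step: step 16

**Remarks and assumptions**

- Reading of the target: units A-B-C-D in that order. All four units are 2R,3R (2,3-cis); units A and B are 3,4-cis (all-cis), unit C is 3,4-trans.
- α is the face of a heterocycle that carries its own C2 aryl group, β the opposite face; Bn = benzyl.
- Assumption for step 14: the enantiomer of the pybox ligand is the one that delivers the S ether; it would be assigned on phenol 9 as a model.

**Route**

Step 1
Reactants: 1 (−)-epicatechin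
Product: 2 5,7,3',4'-tetra-O-benzylepicatechin
Conditions: BnBr (4.4 equiv), K2CO3, DMF, 0 °C to rt
Reagents that add atoms: benzyl bromide, BrCc1ccccc1
Why: Williamson etherification of the four phenols only, since K2CO3 does not deprotonate the C3 alcohol and is too weak to epimerise C2.

Step 2
Reactants: 2 5,7,3',4'-tetra-O-benzylepicatechin
Product: 3 3,5,7,3',4'-penta-O-benzylepicatechin
Conditions: NaH, BnBr, Bu4NI (cat.), THF/DMF, 0 °C to rt
Reagents that add atoms: benzyl bromide, BrCc1ccccc1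
Why: Williamson etherification of the C3 alkoxide, which blocks this alcohol against the later oxidation.

Step 3
Reactants: 3 3,5,7,3',4'-penta-O-benzylepicatechin
Product: 4 8-bromo-3,5,7,3',4'-penta-O-benzylepicatechin (unit D)
Conditions: NBS (1.0 equiv), CH2Cl2, −78 to 0 °C
Reagents that add atoms: N-bromosuccinimide, O=C1CCC(=O)N1Br
Why: electrophilic aromatic bromination goes to C8, the more accessible carbon of ring A (C6 lies between two benzyloxy groups), and caps it for the later 4→6 coupling.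

Step 4
Reactants: 3 3,5,7,3',4'-penta-O-benzylepicatechin
Product: 5 (2R,3R,4S)-3,5,7,3',4'-penta-O-benzylepicatechin-4β-ol
Conditions: DDQ (2 equiv), CH2Cl2/H2O, rt
Reagents that add atoms: water, O
Why: DDQ benzylic oxidation (hydride abstraction at C4, assisted by ring A), and water should add to the cation on the β face, trans to the axial 3-OBn group, which sets C4.

Step 5
Reactants: 5 penta-O-benzylepicatechin-4β-ol
Product: 6 8-iodo-penta-O-benzylepicatechin-4β-ol (unit C)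
Conditions: NIS (1.05 equiv), CH2Cl2, −20 to 0 °C, dark
Reagents that add atoms: N-iodosuccinimide, O=C1CCC(=O)N1I
Why: electrophilic aromatic iodination at C8 by the same site preference as in step 3; the iodide is the later cross-coupling handle and suppresses self-condensation at C8.

Step 6
Reactants: 6 8-iodo-penta-O-benzylepicatechin-4β-ol; 4 8-bromo-penta-O-benzylepicatechin (3 equiv, excess recovered)
Product: 7 deca-O-benzyl 8-iodoepicatechin-(4β→6)-8-bromoepicatechin (units C–D)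
Conditions: Me3SiOTf (0.1 equiv), CH2Cl2, −78 to −40 °C; Et3N quench
Reagents that add atoms: none
Why: Friedel–Crafts interflavan coupling in which the 4-hydroxy group of 6 leaves as water and the C4 cation is attacked by C6 of 4 (C8 is capped by bromine) on the β face, trans to the axial 3-OBn group, so C4 of unit C becomes 4β.

Step 7
Reactants: 5 penta-O-benzylepicatechin-4β-ol
Product: 8 (2R,3S)-3,5,7,3',4'-pentakis(benzyloxy)flavan-4-one
Conditions: Dess–Martin periodinane, NaHCO3, CH2Cl2, rt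
Reagents that add atoms: none
Why: Dess–Martin oxidation of the benzylic alcohol under non-basic conditions, which should leave the 2,3-cis arrangement next to the new ketone intact.

Step 8
Reactants: 9 3,5-bis(benzyloxy)phenol
Product: 10 [3,5-bis(benzyloxy)phenoxy]tri(propan-2-yl)silane
Conditions: TIPSCl, imidazole, DMF, rt
Reagents that add atoms: chlorotri(propan-2-yl)silane, CC(C)[Si](Cl)(C(C)C)C(C)C
Why: silylation marks the oxygen that will become O1 of unit B and makes it a poor, bulky directing group for the next step.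

Step 9
Reactants: 10 [3,5-bis(benzyloxy)phenoxy]tri(propan-2-yl)silane (2 equiv); 8 pentakis(benzyloxy)flavan-4-one
Product: 12 4α-hydroxy-4β-[2,6-bis(benzyloxy)-4-(triisopropylsilyloxy)phenyl] adduct of ketone 8, via aryllithium 11 (not isolated)
Conditions: n-BuLi, THF, 0 °C, 1 h; then 8, −78 to 0 °C; H2O
Reagents that add atoms: n-butyllithium, [Li]CCCC (lithium in 11 only)
Why: directed ortho-metalation between the two cooperating benzyloxy groups fixes the aryl carbon para to the silyloxy group, and 1,2-addition to the ketone is expected trans to the 3-OBn group (the C4 configuration is erased in step 10, so either epimer serves).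

Step 10
Reactants: 12 tertiary alcohol
Product: 13 penta-O-benzylepicatechin carrying at C4, on the α face, a 2,6-bis(benzyloxy)-4-(triisopropylsilyloxy)phenyl group (all-cis)
Conditions: Bu3SnH, CF3CO2H, CH2Cl2, 0 °C
Reagents that add atoms: none
Why: ionic deoxygenation, in which the hydroxy group leaves as water and the doubly benzylic cation takes hydride on the β face, trans to the axial 3α-OBn group, leaving the aryl group on the α face, a selectivity known for 4-aryl-4-hydroxy-2,3-cis-flavans.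

Step 11
Reactants: 13 silyl ether
Product: 14 penta-O-benzylepicatechin carrying at C4 (α) a 2,6-bis(benzyloxy)-4-hydroxyphenyl group (units A–B')
Conditions: Bu4NF, THF, 0 °C; H2O
Reagents that add atoms: none
Why: fluoride-induced desilylation frees only the phenol para to unit A, the future O1.

Step 12
Reactants: 15 4-(benzyloxy)benzaldehyde; 16 ethynylmagnesium bromide
Product: 17 rac-1-[4-(benzyloxy)phenyl]prop-2-yn-1-ol
Conditions: THF, 0 °C; H2O
Reagents that add atoms: none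
Why: Grignard 1,2-addition to the aldehyde; the racemate suffices because step 14 is enantioconvergent.

Step 13
Reactants: 17 rac-1-[4-(benzyloxy)phenyl]prop-2-yn-1-ol
Product: 18 rac-1-[4-(benzyloxy)phenyl]prop-2-yn-1-yl acetate
Conditions: Ac2O, pyridine, DMAP (cat.), CH2Cl2, 0 °C to rt
Reagents that add atoms: acetic anhydride, CC(=O)OC(C)=O
Why: acylation turns the alcohol into the leaving group needed for copper allenylidene formation.

Step 14
Reactants: 14 phenol (1 equiv); 18 rac-propargylic acetate (2 equiv)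
Product: 19 (S)-1-[4-(benzyloxy)phenyl]prop-2-yn-1-yl ether of phenol 14
Conditions: CuOTf·0.5C6H6 (5 mol %, copper in its monovalent state), chiral 2,6-bis(oxazolinyl)pyridine ligand (10 mol %), i-Pr2NEt, ClCH2CH2Cl, −20 °C
Reagents that add atoms: none
Why: copper-catalysed asymmetric propargylic etherification, in which both enantiomers of 18 converge on one copper allenylidene and the phenoxide attacks its γ-carbon on the face left open by the ligand, setting C2 of unit B by catalyst control (the stereocentres of unit A are remote).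

Step 15
Reactants: 19 terminal alkyne; 7 iodide of units C–D (1.1 equiv)
Product: 20 (R)-configured 1,3-diarylpropargyl aryl ether carrying unit A, the open unit B and units C–D (C8 of unit C on the alkyne)
Conditions: Pd(PPh3)4 (10 mol %), CuI (10 mol %), Et3N/THF (degassed), 50 °C
Reagents that add atoms: none
Why: Sonogashira coupling, chemoselective because zerovalent palladium inserts into the C–I bond of unit C well before the C–Br bond of unit D, while the mild amine base should leave the propargylic stereocentre untouched (the descriptor changes from S to R only because the alkyne gains priority).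

Step 16
Reactants: 20 1,3-diarylpropargyl aryl ether
Product: 21 (2S)-4-aryl-2H-chromene (flav-3-ene) of unit B, with unit A at C6 and C8 of unit C at C4
Conditions: [(t-Bu)2(2-biphenylyl)P]Au(NCMe)SbF6 (5 mol %), 4 Å molecular sieves, CH2Cl2, 0 °C to rt
Reagents that add atoms: none
Why: The cationic gold centre (monovalent gold) binds the alkyne, whose C4 terminus is made electrophilic by the trioxygenated ring A of unit C; the carbon of the phloroglucinol ring ortho to O1 attacks C4 in a Friedel–Crafts sense, and rearomatisation with protodeauration releases the chromene. The closest known reaction type is the gold-catalysed intramolecular hydroarylation of aryl propargyl ethers to 2H-chromenes. Ring C of unit B closes in the 6-endo-dig mode through the C4–C4a bond; the 5-exo-dig mode is disfavoured because it would place the positive charge on C3, away from the donor ring. No new stereocentre is formed: C2 is a spectator and keeps its configuration, and it later controls C3 and C4 through the C3=C4 bond made here. Regioselectivity on the arene is not at stake, because unit A sits para to O1 and the two ortho carbons are equivalent, so only the 4→6 isomer can form. The step also needs the benzylic C2–O1 bond to survive, which the soft phosphine–gold catalyst, low temperature and absence of protic acid should secure.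

Step 17
Reactants: 21 4-aryl-2H-chromene
Product: 23 2,3-trans-3,4-trans alcohol of unit B (3β-OH, unit C on the α face of C4), via alkylborane 22 (not isolated)
Conditions: BH3·THF (excess), THF, 0 °C to rt; then NaOH (aq), H2O2, 0 °C to rt
Reagents that add atoms: borane–tetrahydrofuran, B.C1CCOC1 (boron in 22 only); hydrogen peroxide, OO
Why: hydroboration–oxidation adds boron to C3 and hydrogen to C4 in a syn fashion on the β face, anti to the C2 aryl group, which sets C4 (aryl α) and gives the 3β-alcohol with retention on oxidation, as known for flav-3-enes.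

Step 18
Reactants: 23 3β-alcohol
Product: 24 2,4-cis-4-arylflavan-3-one of unit B
Conditions: Dess–Martin periodinane, NaHCO3, CH2Cl2, 0 °C to rt; used crude
Reagents that add atoms: none
Why: Dess–Martin oxidation of the only free alcohol under buffered conditions; the ketone is carried on without chromatography so that the acidic C2 and C4 hydrogens are not exchanged.

Step 19
Reactants: 24 flavan-3-one
Product: 25 octadeca-O-benzyl, 8-bromo (unit D) derivative of the target with the free all-cis 3α-OH in unit B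
Conditions: LiBH(s-Bu)3, LiBr, THF, −78 °C; H2O
Reagents that add atoms: none
Why: reduction with a bulky hydride from the β face, anti to the two pseudo-equatorial aryl groups at C2 and C4, should give the axial 3α-alcohol, the same inversion tactic that converts catechin-type into epicatechin-type flavans.

Step 20
Reactants: 25 protected tetramer
Product: 26 target
Conditions: H2 (1 atm), Pd(OH)2/C, Et3N (1.5 equiv), THF/MeOH/H2O, rt
Reagents that add atoms: none
Why: hydrogenolysis removes the eighteen benzyl ethers and the C8 bromine cap of unit D in one operation, the amine taking up the HBr so that the acid-labile interflavan bonds stay intact.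

**Compound list**

1 | (−)-epicatechin | O[C@@H]1Cc2c(O)cc(O)cc2O[C@@H]1c1ccc(O)c(O)c1 | starting material
2 | 5,7,3',4'-tetra-O-benzylepicatechin | O[C@@H]1Cc2c(OCc9ccccc9)cc(OCc9ccccc9)cc2O[C@@H]1c1ccc(OCc9ccccc9)c(OCc9ccccc9)c1 | intermediate
3 | 3,5,7,3',4'-penta-O-benzylepicatechin | C(c9ccccc9)O[C@@H]1Cc2c(OCc9ccccc9)cc(OCc9ccccc9)cc2O[C@@H]1c1ccc(OCc9ccccc9)c(OCc9ccccc9)c1 | intermediate
4 | 8-bromo-3,5,7,3',4'-penta-O-benzylepicatechin | C(c9ccccc9)O[C@@H]1Cc2c(OCc9ccccc9)cc(OCc9ccccc9)c(Br)c2O[C@@H]1c1ccc(OCc9ccccc9)c(OCc9ccccc9)c1 | intermediate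
5 | (2R,3R,4S)-penta-O-benzylepicatechin-4β-ol | c1c(OCc9ccccc9)cc(OCc9ccccc9)c2c1O[C@H](c1ccc(OCc9ccccc9)c(OCc9ccccc9)c1)[C@H](OCc9ccccc9)[C@H]2O | intermediate
6 | 8-iodo-penta-O-benzylepicatechin-4β-ol | Ic1c(OCc9ccccc9)cc(OCc9ccccc9)c2c1O[C@H](c1ccc(OCc9ccccc9)c(OCc9ccccc9)c1)[C@H](OCc9ccccc9)[C@H]2O | intermediate
7 | deca-O-benzyl 8-iodoepicatechin-(4β→6)-8-bromoepicatechin | Ic1c(OCc9ccccc9)cc(OCc9ccccc9)c2c1O[C@H](c1ccc(OCc9ccccc9)c(OCc9ccccc9)c1)[C@H](OCc9ccccc9)[C@H]2c1c(OCc9ccccc9)c(Br)c2c(c1OCc9ccccc9)C[C@@H](OCc9ccccc9)[C@@H](c1ccc(OCc9ccccc9)c(OCc9ccccc9)c1)O2 | intermediate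
8 | (2R,3S)-3,5,7,3',4'-pentakis(benzyloxy)flavan-4-one | c1c(OCc9ccccc9)cc(OCc9ccccc9)c2c1O[C@H](c1ccc(OCc9ccccc9)c(OCc9ccccc9)c1)[C@H](OCc9ccccc9)C2=O | intermediate
9 | 3,5-bis(benzyloxy)phenol | Oc1cc(OCc2ccccc2)cc(OCc2ccccc2)c1 | starting material
10 | [3,5-bis(benzyloxy)phenoxy]tri(propan-2-yl)silane | CC(C)[Si](C(C)C)(C(C)C)Oc1cc(OCc2ccccc2)cc(OCc2ccccc2)c1 | intermediate
11 | 2,6-bis(benzyloxy)-4-(triisopropylsilyloxy)phenyllithium (not isolated) | [Li]c1c(OCc2ccccc2)cc(O[Si](C(C)C)(C(C)C)C(C)C)cc1OCc1ccccc1 | intermediate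
12 | 4α-hydroxy-4β-aryl adduct of ketone 8 | c1c(OCc9ccccc9)cc(OCc9ccccc9)c2c1O[C@H](c1ccc(OCc9ccccc9)c(OCc9ccccc9)c1)[C@H](OCc9ccccc9)[C@@]2(O)c1c(OCc9ccccc9)cc(O[Si](C(C)C)(C(C)C)C(C)C)cc1OCc9ccccc9 | intermediate
13 | all-cis 4α-[2,6-bis(benzyloxy)-4-(triisopropylsilyloxy)phenyl]-penta-O-benzylepicatechin | c1c(OCc9ccccc9)cc(OCc9ccccc9)c2c1O[C@H](c1ccc(OCc9ccccc9)c(OCc9ccccc9)c1)[C@H](OCc9ccccc9)[C@@H]2c1c(OCc9ccccc9)cc(O[Si](C(C)C)(C(C)C)C(C)C)cc1OCc9ccccc9 | intermediate
14 | all-cis 4α-[2,6-bis(benzyloxy)-4-hydroxyphenyl]-penta-O-benzylepicatechin | c1c(OCc9ccccc9)cc(OCc9ccccc9)c2c1O[C@H](c1ccc(OCc9ccccc9)c(OCc9ccccc9)c1)[C@H](OCc9ccccc9)[C@@H]2c1c(OCc9ccccc9)cc(O)cc1OCc9ccccc9 | intermediate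
15 | 4-(benzyloxy)benzaldehyde | O=Cc1ccc(OCc2ccccc2)cc1 | starting material
16 | ethynylmagnesium bromide | C#C[Mg]Br | starting material
17 | rac-1-[4-(benzyloxy)phenyl]prop-2-yn-1-ol | C#CC(O)c1ccc(OCc2ccccc2)cc1 | intermediate
18 | rac-1-[4-(benzyloxy)phenyl]prop-2-yn-1-yl acetate | C#CC(OC(C)=O)c1ccc(OCc2ccccc2)cc1 | intermediate
19 | (S)-propargyl ether of phenol 14 (terminal alkyne) | C(c9ccccc9)Oc1ccc([C@H](C#C)Oc2cc(OCc9ccccc9)c([C@@H]4c5c(OCc9ccccc9)cc(OCc9ccccc9)cc5O[C@H](c5ccc(OCc9ccccc9)c(OCc9ccccc9)c5)[C@@H]4OCc9ccccc9)c(OCc9ccccc9)c2)cc1 | intermediate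
20 | (R)-1,3-diarylpropargyl aryl ether (full skeleton, unit B open) | C(c9ccccc9)Oc1ccc([C@H](C#Cc3c(OCc9ccccc9)cc(OCc9ccccc9)c4c3O[C@H](c3ccc(OCc9ccccc9)c(OCc9ccccc9)c3)[C@H](OCc9ccccc9)[C@H]4c3c(OCc9ccccc9)c(Br)c4c(c3OCc9ccccc9)C[C@@H](OCc9ccccc9)[C@@H](c3ccc(OCc9ccccc9)c(OCc9ccccc9)c3)O4)Oc2cc(OCc9ccccc9)c([C@@H]4c5c(OCc9ccccc9)cc(OCc9ccccc9)cc5O[C@H](c5ccc(OCc9ccccc9)c(OCc9ccccc9)c5)[C@@H]4OCc9ccccc9)c(OCc9ccccc9)c2)cc1 | intermediate
21 | (2S)-4-aryl-2H-chromene of unit B | C(c9ccccc9)Oc1ccc([C@H]2Oc3cc(OCc9ccccc9)c([C@@H]4c5c(OCc9ccccc9)cc(OCc9ccccc9)cc5O[C@H](c5ccc(OCc9ccccc9)c(OCc9ccccc9)c5)[C@@H]4OCc9ccccc9)c(OCc9ccccc9)c3C(c3c(OCc9ccccc9)cc(OCc9ccccc9)c4c3O[C@H](c3ccc(OCc9ccccc9)c(OCc9ccccc9)c3)[C@H](OCc9ccccc9)[C@H]4c3c(OCc9ccccc9)c(Br)c4c(c3OCc9ccccc9)C[C@@H](OCc9ccccc9)[C@@H](c3ccc(OCc9ccccc9)c(OCc9ccccc9)c3)O4)=C2)cc1 | intermediate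
22 | 3β-boryl (BH2) adduct of 21 (not isolated) | C(c9ccccc9)Oc1ccc([C@H]2Oc3cc(OCc9ccccc9)c([C@@H]4c5c(OCc9ccccc9)cc(OCc9ccccc9)cc5O[C@H](c5ccc(OCc9ccccc9)c(OCc9ccccc9)c5)[C@@H]4OCc9ccccc9)c(OCc9ccccc9)c3[C@@H](c3c(OCc9ccccc9)cc(OCc9ccccc9)c4c3O[C@H](c3ccc(OCc9ccccc9)c(OCc9ccccc9)c3)[C@H](OCc9ccccc9)[C@H]4c3c(OCc9ccccc9)c(Br)c4c(c3OCc9ccccc9)C[C@@H](OCc9ccccc9)[C@@H](c3ccc(OCc9ccccc9)c(OCc9ccccc9)c3)O4)[C@@H]2B)cc1 | intermediate
23 | 2,3-trans-3,4-trans alcohol of unit B (3β-OH) | C(c9ccccc9)Oc1ccc([C@H]2Oc3cc(OCc9ccccc9)c([C@@H]4c5c(OCc9ccccc9)cc(OCc9ccccc9)cc5O[C@H](c5ccc(OCc9ccccc9)c(OCc9ccccc9)c5)[C@@H]4OCc9ccccc9)c(OCc9ccccc9)c3[C@@H](c3c(OCc9ccccc9)cc(OCc9ccccc9)c4c3O[C@H](c3ccc(OCc9ccccc9)c(OCc9ccccc9)c3)[C@H](OCc9ccccc9)[C@H]4c3c(OCc9ccccc9)c(Br)c4c(c3OCc9ccccc9)C[C@@H](OCc9ccccc9)[C@@H](c3ccc(OCc9ccccc9)c(OCc9ccccc9)c3)O4)[C@@H]2O)cc1 | intermediate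
24 | 2,4-cis-4-arylflavan-3-one of unit B | C(c9ccccc9)Oc1ccc([C@H]2Oc3cc(OCc9ccccc9)c([C@@H]4c5c(OCc9ccccc9)cc(OCc9ccccc9)cc5O[C@H](c5ccc(OCc9ccccc9)c(OCc9ccccc9)c5)[C@@H]4OCc9ccccc9)c(OCc9ccccc9)c3[C@@H](c3c(OCc9ccccc9)cc(OCc9ccccc9)c4c3O[C@H](c3ccc(OCc9ccccc9)c(OCc9ccccc9)c3)[C@H](OCc9ccccc9)[C@H]4c3c(OCc9ccccc9)c(Br)c4c(c3OCc9ccccc9)C[C@@H](OCc9ccccc9)[C@@H](c3ccc(OCc9ccccc9)c(OCc9ccccc9)c3)O4)C2=O)cc1 | intermediate
25 | octadeca-O-benzyl 8-bromo (unit D) tetramer, all-cis unit B with free 3α-OH | C(c9ccccc9)Oc1ccc([C@H]2Oc3cc(OCc9ccccc9)c([C@@H]4c5c(OCc9ccccc9)cc(OCc9ccccc9)cc5O[C@H](c5ccc(OCc9ccccc9)c(OCc9ccccc9)c5)[C@@H]4OCc9ccccc9)c(OCc9ccccc9)c3[C@@H](c3c(OCc9ccccc9)cc(OCc9ccccc9)c4c3O[C@H](c3ccc(OCc9ccccc9)c(OCc9ccccc9)c3)[C@H](OCc9ccccc9)[C@H]4c3c(OCc9ccccc9)c(Br)c4c(c3OCc9ccccc9)C[C@@H](OCc9ccccc9)[C@@H](c3ccc(OCc9ccccc9)c(OCc9ccccc9)c3)O4)[C@H]2O)cc1 | intermediate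
26 | CNP0103636.2 | Oc1ccc([C@H]2Oc3cc(O)c([C@@H]4c5c(O)cc(O)cc5O[C@H](c5ccc(O)c(O)c5)[C@@H]4O)c(O)c3[C@@H](c3c(O)cc(O)c4c3O[C@H](c3ccc(O)c(O)c3)[C@H](O)[C@H]4c3c(O)cc4c(c3O)C[C@@H](O)[C@@H](c3ccc(O)c(O)c3)O4)[C@H]2O)cc1 | target

**Step count and risks**

Total step count: 20.
Longest linear sequence: 14 steps (1 → 2 → 3 → 5 → 8 → 12 → 13 → 14 → 19 → 20 → 21 → 23 → 24 → 25 → 26).

Steps most likely to fail:

1. Step 16 (key step). The gold centre may ionise the benzylic, propargylic C2–O1 bond, which would scramble C2 or fragment the ether, or the cyclisation may stall at the congested C4. Fallback: from 20, iodonium-induced 6-endo-dig cyclisation (I2, NaHCO3, MeCN/CH2Cl2, 0 °C) should give the 3-iodo-2H-chromene F1. The vinylic iodine is then removed with Bu3SnH and catalytic Pd(PPh3)4 (THF, rt, aryl bromide untouched), and the route is rejoined at 21.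

2. Step 17. Borane uptake may be slow at the trisubstituted alkene, which is flanked by the perpendicular ring A of unit C, or facial selectivity may erode. Fallback: from 20 through the 3-iodo-2H-chromene F1 described above, Miyaura borylation (B2pin2, PdCl2(dppf), KOAc, dioxane, 80 °C; the vinylic iodide should react well before the hindered aryl bromide) should give the alkenyl pinacol boronate F2. Oxidation with NaBO3·4H2O (THF/H2O, rt) then gives the enol, which is expected to ketonise with protonation of C4 on the β face, anti to the C2 aryl group. The route is rejoined at 24 with no addition across C3=C4.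

3. Step 15. Oxidative addition at the di-ortho-oxygenated aryl iodide may be slow, so that alkyne homocoupling and base-induced propargyl-to-allenyl isomerisation consume 19. Fallback: from 7, Sonogashira coupling with excess ethynyltrimethylsilane (Pd(PPh3)4, CuI, Et3N, 60 °C) should give the silylalkyne F3, and K2CO3/MeOH the terminal alkyne F4. Addition of its zinc acetylide to aldehyde 15 (Et2Zn, Ti(Oi-Pr)4, the BINOL enantiomer that gives the S alcohol, toluene) gives the (S)-propargylic alcohol F5. Mitsunobu etherification with phenol 14 (PPh3, DIAD, toluene, 0 °C, inversion at C2) rejoins the route at 20.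

**Further compounds**

F1 | step 16 | 3-iodo-4-aryl-2H-chromene of unit B | C(c9ccccc9)Oc1ccc([C@H]2Oc3cc(OCc9ccccc9)c([C@@H]4c5c(OCc9ccccc9)cc(OCc9ccccc9)cc5O[C@H](c5ccc(OCc9ccccc9)c(OCc9ccccc9)c5)[C@@H]4OCc9ccccc9)c(OCc9ccccc9)c3C(c3c(OCc9ccccc9)cc(OCc9ccccc9)c4c3O[C@H](c3ccc(OCc9ccccc9)c(OCc9ccccc9)c3)[C@H](OCc9ccccc9)[C@H]4c3c(OCc9ccccc9)c(Br)c4c(c3OCc9ccccc9)C[C@@H](OCc9ccccc9)[C@@H](c3ccc(OCc9ccccc9)c(OCc9ccccc9)c3)O4)=C2I)cc1
F2 | step 17 | 3-(pinacolatoboryl)-4-aryl-2H-chromene of unit B | C(c9ccccc9)Oc1ccc([C@H]2Oc3cc(OCc9ccccc9)c([C@@H]4c5c(OCc9ccccc9)cc(OCc9ccccc9)cc5O[C@H](c5ccc(OCc9ccccc9)c(OCc9ccccc9)c5)[C@@H]4OCc9ccccc9)c(OCc9ccccc9)c3C(c3c(OCc9ccccc9)cc(OCc9ccccc9)c4c3O[C@H](c3ccc(OCc9ccccc9)c(OCc9ccccc9)c3)[C@H](OCc9ccccc9)[C@H]4c3c(OCc9ccccc9)c(Br)c4c(c3OCc9ccccc9)C[C@@H](OCc9ccccc9)[C@@H](c3ccc(OCc9ccccc9)c(OCc9ccccc9)c3)O4)=C2B3OC(C)(C)C(C)(C)O3)cc1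
F3 | step 15 | 8-(trimethylsilylethynyl) analogue of 7 | C[Si](C)(C)C#Cc3c(OCc9ccccc9)cc(OCc9ccccc9)c4c3O[C@H](c3ccc(OCc9ccccc9)c(OCc9ccccc9)c3)[C@H](OCc9ccccc9)[C@H]4c3c(OCc9ccccc9)c(Br)c4c(c3OCc9ccccc9)C[C@@H](OCc9ccccc9)[C@@H](c3ccc(OCc9ccccc9)c(OCc9ccccc9)c3)O4
F4 | step 15 | 8-ethynyl analogue of 7 | C#Cc3c(OCc9ccccc9)cc(OCc9ccccc9)c4c3O[C@H](c3ccc(OCc9ccccc9)c(OCc9ccccc9)c3)[C@H](OCc9ccccc9)[C@H]4c3c(OCc9ccccc9)c(Br)c4c(c3OCc9ccccc9)C[C@@H](OCc9ccccc9)[C@@H](c3ccc(OCc9ccccc9)c(OCc9ccccc9)c3)O4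
F5 | step 15 | (S)-1-[4-(benzyloxy)phenyl]-3-aryl-prop-2-yn-1-ol (aryl = C8 of unit C in units C–D) | C(c9ccccc9)Oc1ccc([C@@H](C#Cc3c(OCc9ccccc9)cc(OCc9ccccc9)c4c3O[C@H](c3ccc(OCc9ccccc9)c(OCc9ccccc9)c3)[C@H](OCc9ccccc9)[C@H]4c3c(OCc9ccccc9)c(Br)c4c(c3OCc9ccccc9)C[C@@H](OCc9ccccc9)[C@@H](c3ccc(OCc9ccccc9)c(OCc9ccccc9)c3)O4)O)cc1
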